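**Strategy.** The lactone ring (O1, C2, C3, C4, C5) is opened to the chain C5–C4–C3–C2, whose adjacent CH(CH2Ar) centres C4 and C3 carry no heteroatom. Both are grown from boron: a benzyloxymethyl pinacol boronate (C5) is extended in one flask by two sparteine-derived lithiated 2-arylethyl carbamates, first the veratryl one with (+)-sparteine, then the MOM-protected syringyl one with (−)-sparteine. Each 1,2-metallate shift forms one C–C bond (C5–C4, then C4–C3) and one stereocentre under reagent control and leaves a C–B bond at C3, from which C2 is added as the carboxyl carbon. Hydrogenolysis and acid then close the ring and free the phenol.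

Key step: step 6

Remark: the trans-(3R,4R) lactone requires carbenoids of opposite configuration, so (+)-sparteine (R carbenoid) is assigned to the veratryl carbamate and (−)-sparteine (S carbenoid) to the syringyl carbamate; both alkaloids are taken as commercially available.

**Step 1**
Reactants: 1 2-(3,4-dimethoxyphenyl)ethanol
Product: 2 2-(3,4-dimethoxyphenyl)ethyl N,N-diisopropylcarbamate
Conditions: iPr2NCOCl, Et3N, CH2Cl2, reflux
Reagents that add atoms: N,N-diisopropylcarbamoyl chloride, CC(C)N(C(C)C)C(=O)Cl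
Why: O-acylation of the primary alcohol by the carbamoyl chloride (carbamate formation) is the only reaction open to 1 and installs the hindered carbamate that later directs lithiation and serves as leaving group.

**Step 2**
Reactants: 3 4-allyl-2,6-dimethoxyphenol
Product: 4 5-allyl-1,3-dimethoxy-2-(methoxymethoxy)benzene
Conditions: MOMCl, iPr2NEt, CH2Cl2, 0 → 20 °C
Reagents that add atoms: chloromethyl methyl ether, COCCl
Why: Base-mediated O-alkylation of the phenol (MOM acetal formation) masks the only acidic proton as a group that resists sBuLi, has no free ortho position for directed metalation because both neighbours carry OMe, and is removed by acid at the end.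

**Step 3**
Reactants: 4 5-allyl-1,3-dimethoxy-2-(methoxymethoxy)benzene
Product: 6 2-[3,5-dimethoxy-4-(methoxymethoxy)phenyl]ethanol, via ozonide 5 (not isolated)
Conditions: O3, CH2Cl2, −78 °C (Sudan red 7B end point); then NaBH4, MeOH, −78 → 20 °C
Reagents that add atoms: ozone, [O-][O+]=O
Why: Criegee ozonolysis of the terminal alkene should be far faster than attack on the arene when ozone is stopped at the indicator end point, and NaBH4 reduces ozonide 5 straight to the primary alcohol, so no enolisable aldehyde has to be isolated.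

**Step 4**
Reactants: 6 2-[3,5-dimethoxy-4-(methoxymethoxy)phenyl]ethanol
Product: 7 2-[3,5-dimethoxy-4-(methoxymethoxy)phenyl]ethyl N,N-diisopropylcarbamate
Conditions: iPr2NCOCl, Et3N, CH2Cl2, reflux
Reagents that add atoms: N,N-diisopropylcarbamoyl chloride, CC(C)N(C(C)C)C(=O)Cl
Why: The same carbamate formation as in step 1, under basic conditions that leave the MOM acetal and the methyl ethers untouched.

**Step 5**
Reactants: 8 2-(bromomethyl)-4,4,5,5-tetramethyl-1,3,2-dioxaborolane
Product: 9 2-[(benzyloxy)methyl]-4,4,5,5-tetramethyl-1,3,2-dioxaborolane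
Conditions: BnOH, NaH, THF, 0 °C; then 8, DMSO, 20 → 50 °C
Reagents that add atoms: benzyl alcohol, OCc1ccccc1
Why: Benzyloxide adds to boron and the oxygen group then shifts from boron to carbon with loss of bromide (Matteson-type substitution of an α-halo boronic ester), which amounts to a Williamson etherification at the CH2Br carbon.

**Step 6**
Reactants: 9 2-[(benzyloxy)methyl]-4,4,5,5-tetramethyl-1,3,2-dioxaborolane; 2 2-(3,4-dimethoxyphenyl)ethyl N,N-diisopropylcarbamate; 7 2-[3,5-dimethoxy-4-(methoxymethoxy)phenyl]ethyl N,N-diisopropylcarbamate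
Product: 15 2-[(2R,3R)-4-(benzyloxy)-3-(3,4-dimethoxybenzyl)-1-[3,5-dimethoxy-4-(methoxymethoxy)phenyl]butan-2-yl]-4,4,5,5-tetramethyl-1,3,2-dioxaborolane, via (R)-lithiated carbamate 10 (not isolated), via boronate complex 11 (not isolated), via (S)-boronic ester 12 (not isolated), via (S)-lithiated carbamate 13 (not isolated), via boronate complex 14 (not isolated)
Conditions: 2 (1.3 equiv), sBuLi (1.25 equiv), (+)-sparteine, Et2O, −78 °C, 5 h; 9 (1.0 equiv), −78 °C, then 35 °C; mixture cooled to −78 °C and cannulated into 7 (1.6 equiv), sBuLi (1.5 equiv), (−)-sparteine, Et2O, −78 °C; then 35 °C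
Reagents that add atoms: none
Why: sBuLi–sparteine removes one enantiotopic proton next to the carbamate oxygen (Hoppe lithiation), so (+)-sparteine gives the R-configured lithium compound 10 and (−)-sparteine the S-configured 13, each of which is trapped by the boronic ester with retention as boronate complex 11 or 14. On warming, the carbon group on boron (CH2OBn in 11, the C4 alkyl group in 14) moves to the carbenoid carbon anti to the departing carbamate, with inversion at that carbon and retention in the migrating group, which forms C5–C4 and then C4–C3. This is the known lithiation–borylation (reagent-controlled Matteson-type) homologation of pinacol boronic esters, run twice in sequence; no ring is closed. C4 is fixed by carbenoid 10 (giving S-configured 12) and C3 by carbenoid 13, independently of the substrate, and the opposite senses of the two carbenoids are what place the benzyl groups syn on the extended chain, hence trans in the later lactone (2R,3R in 15). The step needs the 1,2-shift to outrun β-elimination of benzyloxide from 14 and α-deprotonation to outrun benzylic deprotonation; an unactivated benzyl ether in a medium free of Lewis acid is a poor leaving group and a secondary alkyl group migrates readily, while the carbamate carbonyl directs sBuLi to the O–CH2 protons. Over-homologation should not occur because surplus carbenoid decomposes well below the temperature at which 11 and 14 rearrange.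

**Step 7**
Reactants: 15 2-[(2R,3R)-4-(benzyloxy)-3-(3,4-dimethoxybenzyl)-1-[3,5-dimethoxy-4-(methoxymethoxy)phenyl]butan-2-yl]-4,4,5,5-tetramethyl-1,3,2-dioxaborolane
Product: 18 (2R,3R)-4-(benzyloxy)-3-(3,4-dimethoxybenzyl)-2-[3,5-dimethoxy-4-(methoxymethoxy)benzyl]butanoic acid, via α-chloro boronic ester 16 (not isolated), via aldehyde 17 (not isolated)
Conditions: CH2Cl2, nBuLi, THF, −100 °C; 15, −100 → 20 °C; then NaClO2, NaH2PO4, 2-methyl-2-butene, tBuOH/H2O, 20 °C
Reagents that add atoms: dichloromethane, ClCCl; sodium chlorite, [Na+].[O-]Cl=O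
Why: Matteson homologation, in which LiCHCl2 adds to boron and the secondary alkyl group shifts to carbon with loss of chloride and retention at C3, followed by chlorite oxidation of α-chloro boronic ester 16 through aldehyde 17 to the acid (C–B oxidation, loss of chloride, Pinnick oxidation), with 2-methyl-2-butene trapping HOCl so that the electron-rich rings are not chlorinated.

**Step 8**
Reactants: 18 (2R,3R)-4-(benzyloxy)-3-(3,4-dimethoxybenzyl)-2-[3,5-dimethoxy-4-(methoxymethoxy)benzyl]butanoic acid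
Product: 21 (3R,4R)-4-(3,4-dimethoxybenzyl)-3-(4-hydroxy-3,5-dimethoxybenzyl)dihydrofuran-2(3H)-one, via hydroxy acid 19 (not isolated), via MOM lactone 20 (not isolated)
Conditions: H2 (1 atm), Pd/C, MeOH, 20 °C; filter; HCl (1.25 M in MeOH), 40 °C; concentrate from toluene
Reagents that add atoms: none
Why: Hydrogenolysis of the benzyl ether over Pd/C frees the C5 hydroxyl of 19, which under HCl in MeOH lactonises by 5-exo-trig acyl substitution to 20, and the same acid cleaves the aryl MOM acetal with formaldehyde held as dimethoxymethane, neither stereocentre being touched and the trans lactone being the thermodynamically preferred isomer in any case.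

**Compound list**

1 | 2-(3,4-dimethoxyphenyl)ethanol | COc1ccc(CCO)cc1OC | starting material
2 | 2-(3,4-dimethoxyphenyl)ethyl N,N-diisopropylcarbamate | COc1ccc(CCOC(=O)N(C(C)C)C(C)C)cc1OC | intermediate
3 | 4-allyl-2,6-dimethoxyphenol | C=CCc1cc(OC)c(O)c(OC)c1 | starting material
4 | 5-allyl-1,3-dimethoxy-2-(methoxymethoxy)benzene | C=CCc1cc(OC)c(OCOC)c(OC)c1 | intermediate
5 | 3-[3,5-dimethoxy-4-(methoxymethoxy)benzyl]-1,2,4-trioxolane (ozonide, racemic) | COCOc1c(OC)cc(CC2OCOO2)cc1OC | intermediate
6 | 2-[3,5-dimethoxy-4-(methoxymethoxy)phenyl]ethanol | COCOc1c(OC)cc(CCO)cc1OC | intermediate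
7 | 2-[3,5-dimethoxy-4-(methoxymethoxy)phenyl]ethyl N,N-diisopropylcarbamate | COCOc1c(OC)cc(CCOC(=O)N(C(C)C)C(C)C)cc1OC | intermediate
8 | 2-(bromomethyl)-4,4,5,5-tetramethyl-1,3,2-dioxaborolane | CC1(C)OB(CBr)OC1(C)C | starting material
9 | 2-[(benzyloxy)methyl]-4,4,5,5-tetramethyl-1,3,2-dioxaborolane | CC1(C)OB(COCc2ccccc2)OC1(C)C | intermediate
10 | (1R)-2-(3,4-dimethoxyphenyl)-1-lithioethyl N,N-diisopropylcarbamate, (+)-sparteine complex | [Li][C@H](Cc1ccc(OC)c(OC)c1)OC(=O)N(C(C)C)C(C)C | intermediate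
11 | lithium (benzyloxymethyl)[(1R)-1-(N,N-diisopropylcarbamoyloxy)-2-(3,4-dimethoxyphenyl)ethyl](pinacolato)borate | [Li+].CC1(C)O[B-](COCc2ccccc2)([C@H](Cc2ccc(OC)c(OC)c2)OC(=O)N(C(C)C)C(C)C)OC1(C)C | intermediate
12 | 2-[(2S)-1-(benzyloxy)-3-(3,4-dimethoxyphenyl)propan-2-yl]-4,4,5,5-tetramethyl-1,3,2-dioxaborolane | C(OCc1ccccc1)[C@H](Cc1ccc(OC)c(OC)c1)B1OC(C)(C)C(C)(C)O1 | intermediate
13 | (1S)-2-[3,5-dimethoxy-4-(methoxymethoxy)phenyl]-1-lithioethyl N,N-diisopropylcarbamate, (−)-sparteine complex | [Li][C@@H](Cc1cc(OC)c(OCOC)c(OC)c1)OC(=O)N(C(C)C)C(C)C | intermediate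
14 | lithium [(2S)-1-(benzyloxy)-3-(3,4-dimethoxyphenyl)propan-2-yl][(1S)-1-(N,N-diisopropylcarbamoyloxy)-2-[3,5-dimethoxy-4-(methoxymethoxy)phenyl]ethyl](pinacolato)borate | [Li+].CC1(C)O[B-]([C@H](COCc2ccccc2)Cc2ccc(OC)c(OC)c2)([C@@H](Cc2cc(OC)c(OCOC)c(OC)c2)OC(=O)N(C(C)C)C(C)C)OC1(C)C | intermediate
15 | 2-[(2R,3R)-4-(benzyloxy)-3-(3,4-dimethoxybenzyl)-1-[3,5-dimethoxy-4-(methoxymethoxy)phenyl]butan-2-yl]-4,4,5,5-tetramethyl-1,3,2-dioxaborolane | C(OCc1ccccc1)[C@H](Cc1ccc(OC)c(OC)c1)[C@@H](Cc1cc(OC)c(OCOC)c(OC)c1)B1OC(C)(C)C(C)(C)O1 | intermediate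
16 | 2-[(2R,3R)-4-(benzyloxy)-1-chloro-3-(3,4-dimethoxybenzyl)-2-[3,5-dimethoxy-4-(methoxymethoxy)benzyl]butyl]-4,4,5,5-tetramethyl-1,3,2-dioxaborolane (both C1 epimers) | ClC([C@H](Cc1cc(OC)c(OCOC)c(OC)c1)[C@H](COCc1ccccc1)Cc1ccc(OC)c(OC)c1)B1OC(C)(C)C(C)(C)O1 | intermediate
17 | (2R,3R)-4-(benzyloxy)-3-(3,4-dimethoxybenzyl)-2-[3,5-dimethoxy-4-(methoxymethoxy)benzyl]butanal | O=C[C@H](Cc1cc(OC)c(OCOC)c(OC)c1)[C@H](COCc1ccccc1)Cc1ccc(OC)c(OC)c1 | intermediate
18 | (2R,3R)-4-(benzyloxy)-3-(3,4-dimethoxybenzyl)-2-[3,5-dimethoxy-4-(methoxymethoxy)benzyl]butanoic acid | OC(=O)[C@H](Cc1cc(OC)c(OCOC)c(OC)c1)[C@H](COCc1ccccc1)Cc1ccc(OC)c(OC)c1 | intermediate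
19 | (2R,3R)-3-(3,4-dimethoxybenzyl)-4-hydroxy-2-[3,5-dimethoxy-4-(methoxymethoxy)benzyl]butanoic acid | OC(=O)[C@H](Cc1cc(OC)c(OCOC)c(OC)c1)[C@H](CO)Cc1ccc(OC)c(OC)c1 | intermediate
20 | (3R,4R)-4-(3,4-dimethoxybenzyl)-3-[3,5-dimethoxy-4-(methoxymethoxy)benzyl]dihydrofuran-2(3H)-one | COc1ccc(C[C@H]2COC(=O)[C@@H]2Cc2cc(OC)c(OCOC)c(OC)c2)cc1OC | intermediate
21 | (3R,4R)-4-(3,4-dimethoxybenzyl)-3-(4-hydroxy-3,5-dimethoxybenzyl)dihydrofuran-2(3H)-one | COc1ccc(C[C@H]2COC(=O)[C@@H]2Cc2cc(OC)c(O)c(OC)c2)cc1OC | target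

**Totals**

Total step count: 8. Longest linear sequence: 6 steps (3 → 4 → 6 → 7 → 15 → 18 → 21, steps 2, 3, 4, 6, 7, 8).

**Steps most likely to fail**

Step 6. The crowded secondary boronic ester may be captured incompletely in the second stage. The β-benzyloxy boronate complex may also lose benzyloxide by β-elimination at the temperature the carbamate needs to leave, and benzylic deprotonation of the carbamates followed by loss of carbamate would drain material further. The fallback separates the two stages and changes the second leaving group; it sets out from 6 and 12 and returns at 15. Boronic ester 12 is isolated after the first stage. Alcohol 6 is esterified (2,4,6-triisopropylbenzoyl chloride, Et3N, DMAP, CH2Cl2) to 2-[3,5-dimethoxy-4-(methoxymethoxy)phenyl]ethyl 2,4,6-triisopropylbenzoate F1. This is deprotonated with sBuLi and (−)-sparteine in Et2O at −78 °C to the (S)-lithiated benzoate F2. Purified 12 is added to give boronate complex F3, whose benzoate should depart on warming to about 0–20 °C, well below the temperature that threatens the benzyloxy group, and 15 is reached.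

Step 7. The bulky dichloromethyl carbenoid may add slowly to the β-branched secondary boronic ester, and hypochlorous acid may chlorinate the electron-rich rings during the chlorite stage. The fallback sets out from 15 and returns at 18. Chloromethyllithium made in the flask (BrCH2Cl, nBuLi, THF, −78 °C) should insert a CH2 group to give 2-[(2R,3R)-4-(benzyloxy)-3-(3,4-dimethoxybenzyl)-2-[3,5-dimethoxy-4-(methoxymethoxy)benzyl]butyl]-4,4,5,5-tetramethyl-1,3,2-dioxaborolane F4. NaBO3·4H2O in THF/H2O oxidises the C–B bond to (2R,3R)-4-(benzyloxy)-3-(3,4-dimethoxybenzyl)-2-[3,5-dimethoxy-4-(methoxymethoxy)benzyl]butan-1-ol F5. TEMPO with PhI(OAc)2 in MeCN/H2O then takes F5 through aldehyde 17 to acid 18.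

Step 3. Ozone may attack the electron-rich trioxygenated ring once the alkene is consumed, or reduction of the ozonide may stall. The fallback sets out from 4 and returns at 6. Dihydroxylation (OsO4 cat., N-methylmorpholine N-oxide, acetone/H2O) gives 3-[3,5-dimethoxy-4-(methoxymethoxy)phenyl]propane-1,2-diol F6. NaIO4 in THF/H2O cleaves it to [3,5-dimethoxy-4-(methoxymethoxy)phenyl]acetaldehyde F7, which is reduced at once with NaBH4 in MeOH to 6.

**Further compounds**

F1 | step 6 | 2-[3,5-dimethoxy-4-(methoxymethoxy)phenyl]ethyl 2,4,6-triisopropylbenzoate | COCOc1c(OC)cc(CCOC(=O)c2c(C(C)C)cc(C(C)C)cc2C(C)C)cc1OC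
F2 | step 6 | (1S)-2-[3,5-dimethoxy-4-(methoxymethoxy)phenyl]-1-lithioethyl 2,4,6-triisopropylbenzoate, (−)-sparteine complex | [Li][C@@H](Cc1cc(OC)c(OCOC)c(OC)c1)OC(=O)c1c(C(C)C)cc(C(C)C)cc1C(C)C
F3 | step 6 | lithium [(2S)-1-(benzyloxy)-3-(3,4-dimethoxyphenyl)propan-2-yl][(1S)-2-[3,5-dimethoxy-4-(methoxymethoxy)phenyl]-1-(2,4,6-triisopropylbenzoyloxy)ethyl](pinacolato)borate | [Li+].CC1(C)O[B-]([C@H](COCc2ccccc2)Cc2ccc(OC)c(OC)c2)([C@@H](Cc2cc(OC)c(OCOC)c(OC)c2)OC(=O)c2c(C(C)C)cc(C(C)C)cc2C(C)C)OC1(C)C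
F4 | step 7 | 2-[(2R,3R)-4-(benzyloxy)-3-(3,4-dimethoxybenzyl)-2-[3,5-dimethoxy-4-(methoxymethoxy)benzyl]butyl]-4,4,5,5-tetramethyl-1,3,2-dioxaborolane | CC1(C)OB(C[C@H](Cc2cc(OC)c(OCOC)c(OC)c2)[C@H](COCc2ccccc2)Cc2ccc(OC)c(OC)c2)OC1(C)C
F5 | step 7 | (2R,3R)-4-(benzyloxy)-3-(3,4-dimethoxybenzyl)-2-[3,5-dimethoxy-4-(methoxymethoxy)benzyl]butan-1-ol | OC[C@H](Cc1cc(OC)c(OCOC)c(OC)c1)[C@H](COCc1ccccc1)Cc1ccc(OC)c(OC)c1
F6 | step 3 | 3-[3,5-dimethoxy-4-(methoxymethoxy)phenyl]propane-1,2-diol (racemic) | COCOc1c(OC)cc(CC(O)CO)cc1OC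
F7 | step 3 | [3,5-dimethoxy-4-(methoxymethoxy)phenyl]acetaldehyde | COCOc1c(OC)cc(CC=O)cc1OC
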